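**Plan**

- Retrosynthesis: the six O-alkyl groups come off last. Ring C is then cut at C1–C6, C2–C3 and C3–C4 into an aryl ethynyl ether (C1 and C2, ring B oxygen already on C1) and 4-bromo-3-ethoxycyclobutenone (C3–C6, bromine already on the future C4).
- The ynol ether is cut at its O–C(sp) bond to the ring A–B phenol and trichloroethylene, the A–B diaryl ether at the ring B C–O bond (Ullmann), and the cyclobutenone into bromoketene and ethoxyacetylene.
- Forward: rings A and B are bought as arenes and joined first, the ring B phenol is turned into the ynol ether, ring C is built last by Danheiser benzannulation, and global dealkylation ends the route.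
- Enabling feature: in ring C, C1 carries the ether oxygen and C3 and C5 the hydroxyls. This 1,3,5-trioxygenation is what a ketene carbonyl (C3), an ynol ether (C1) and a 3-alkoxycyclobutenone (C5) deliver. C4–Br lies between C3 and C5 and para to C1, which is where the sp3 carbon of the cyclobutenone ends up.
- Stereochemistry: the target has no stereocenter; the single stereocenter of the racemic cyclobutenone is erased on aromatization.

Key step: step 7

Remark: the bromocyclobutenone is made and used as the racemate. The alkene geometries drawn for the transient ketenes are those expected from outward rotation of bromine and those required for ring closure.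

**Route**

Step 1
Reactants: 1 4-bromo-2,6-dimethoxyphenol
Product: 2 2-(benzyloxy)-5-bromo-1,3-dimethoxybenzene
Conditions: BnBr, K2CO3, DMF, 20 → 50 °C
Reagents that add atoms: benzyl bromide, BrCc1ccccc1
Why: Williamson etherification of the phenoxide should be clean and masks the O–H that would otherwise compete as nucleophile in the copper coupling.

Step 2
Reactants: 2 2-(benzyloxy)-5-bromo-1,3-dimethoxybenzene; 3 2,4,6-trimethoxyphenol
Product: 4 2-(benzyloxy)-1,3-dimethoxy-5-(2,4,6-trimethoxyphenoxy)benzene
Conditions: CuI (10 mol %), picolinic acid (20 mol %), K3PO4, DMSO, 90 °C, argon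
Reagents that add atoms: none
Why: Ullmann-type copper-catalysed diaryl ether coupling should succeed because the bromide has no ortho substituent and the picolinic acid system is known to accept di-ortho-substituted phenols.

Step 3
Reactants: 4 2-(benzyloxy)-1,3-dimethoxy-5-(2,4,6-trimethoxyphenoxy)benzene
Product: 5 2,6-dimethoxy-4-(2,4,6-trimethoxyphenoxy)phenol
Conditions: H2 (1 atm), 10% Pd/C, EtOAc/MeOH, 20 °C
Reagents that add atoms: none
Why: Catalytic hydrogenolysis of the benzyl aryl ether should free the ring B phenol, since no halogen is present at this stage and methyl and diaryl ethers are inert.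

Step 4
Reactants: 5 2,6-dimethoxy-4-(2,4,6-trimethoxyphenoxy)phenol; 6 trichloroethylene
Product: 7 2-{[(E)-1,2-dichloroethenyl]oxy}-1,3-dimethoxy-5-(2,4,6-trimethoxyphenoxy)benzene
Conditions: K2CO3, DMF, 70 °C
Reagents that add atoms: none
Why: Base converts trichloroethylene into dichloroacetylene in the flask, and anti addition of the phenoxide across it (the known dichlorovinyl ether synthesis from phenols) should give the (E)-ether even with the hindered oxygen, because the electrophile is a slim sp carbon.

Step 5
Reactants: 7 2-{[(E)-1,2-dichloroethenyl]oxy}-1,3-dimethoxy-5-(2,4,6-trimethoxyphenoxy)benzene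
Product: 10 2-(ethynyloxy)-1,3-dimethoxy-5-(2,4,6-trimethoxyphenoxy)benzene, via chloroalkyne 8 (not isolated), via lithium acetylide 9 (not isolated)
Conditions: n-BuLi (2.3 equiv), THF, −78 → −40 °C; then H2O, −78 → 0 °C; used at once as a toluene solution
Reagents that add atoms: none
Why: The established dichlorovinyl ether route to ynol ethers (deprotonation and loss of LiCl to the chloroalkyne, chlorine–lithium exchange to the lithium aryloxyacetylide, protonation) should give the terminal ynol ether, the low temperature keeping ortho-lithiation of the methoxyarenes from competing.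

Step 6
Reactants: 11 bromoacetyl bromide; 12 ethoxyacetylene
Product: 14 rac-4-bromo-3-ethoxycyclobut-2-en-1-one, via bromoketene 13 (not isolated)
Conditions: Et3N (slow addition), 12 (2 equiv), Et2O, −20 → 20 °C; rapid filtration through deactivated silica
Reagents that add atoms: none
Why: Dehydrobromination gives bromoketene, which the strongly nucleophilic alkoxyalkyne should trap in a ketene–alkyne (2+2) cycloaddition as known for acid halide-derived ketenes, the terminal alkyne carbon bonding to the ketene carbonyl carbon so that ethoxy ends at C3 and bromine at C4.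

Step 7
Reactants: 10 2-(ethynyloxy)-1,3-dimethoxy-5-(2,4,6-trimethoxyphenoxy)benzene; 14 rac-4-bromo-3-ethoxycyclobut-2-en-1-one
Product: 19 2-bromo-5-[2,6-dimethoxy-4-(2,4,6-trimethoxyphenoxy)phenoxy]-3-ethoxyphenol, via bromovinylketene 15 (not isolated), via vinylcyclobutenone 16 (not isolated), via dienylketene 17 (not isolated), via cyclohexadienone 18 (not isolated)
Conditions: 14 (1.5 equiv), toluene, 80 °C then 110 °C, argon
Reagents that add atoms: none
Why: Proposed new method: on heating, 14 should open by 4π electrocyclic ring opening (bromine turning outward) to bromovinylketene 15, whose ketene carbon is attacked by the nucleophilic terminal carbon of 10 while the ketene α-carbon bonds to the oxygen-bearing alkyne carbon, giving vinylcyclobutenone 16 by (2+2) cycloaddition and with it the ring C bonds C2–C3 and C1–C6. A second 4π opening gives dienylketene 17, and ring C closes by thermal disrotatory 6π electrocyclization (bond C3–C4) to dienone 18, the same keto tautomer through which ortho-bromination of a phenol passes, so enolization to 19 should be fast. The closest known reaction type is the Danheiser benzannulation of cyclobutenones with alkoxy- and siloxyalkynes to resorcinol monoethers; a cyclobutenone carrying hydrogen and bromine at C4 and an aryl ethynyl ether have not been used as partners, although 4-halocyclobutenones are known to open reversibly to halovinylketenes near 100 °C and ynamides, which are no more nucleophilic than 10, take part in the same annulation. No stereocenter is created, since those of 14, 16 and 18 are racemic and vanish on aromatization. The one selectivity needed is the orientation of the (2+2) step, fixed by the polarization of the ynol ether, which places the aryloxy group meta to the new hydroxyl and para to bromine; the bromine position is fixed because it sits on the sp3 carbon of 14 that becomes C4.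

Step 8
Reactants: 19 2-bromo-5-[2,6-dimethoxy-4-(2,4,6-trimethoxyphenoxy)phenoxy]-3-ethoxyphenol
Product: 20 2-[4-(4-bromo-3,5-dihydroxyphenoxy)-3,5-dihydroxyphenoxy]benzene-1,3,5-triol
Conditions: BBr3 (12 equiv), CH2Cl2, −78 → 20 °C; then H2O, 0 °C, work-up under argon
Reagents that add atoms: none
Why: Lewis acid-mediated cleavage of aryl alkyl ethers by BBr3 should remove the five methyl groups and the ethyl group while leaving the diaryl ether C–O bonds and the aryl C–Br bond untouched.

**Compound list**

1 | 4-bromo-2,6-dimethoxyphenol | COc1cc(Br)cc(OC)c1O | starting material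
2 | 2-(benzyloxy)-5-bromo-1,3-dimethoxybenzene | COc1cc(Br)cc(OC)c1OCc1ccccc1 | intermediate
3 | 2,4,6-trimethoxyphenol | COc1cc(OC)c(O)c(OC)c1 | starting material
4 | 2-(benzyloxy)-1,3-dimethoxy-5-(2,4,6-trimethoxyphenoxy)benzene | COc1cc(Oc2c(OC)cc(OC)cc2OC)cc(OC)c1OCc1ccccc1 | intermediate
5 | 2,6-dimethoxy-4-(2,4,6-trimethoxyphenoxy)phenol | COc1cc(Oc2c(OC)cc(OC)cc2OC)cc(OC)c1O | intermediate
6 | trichloroethylene | ClC=C(Cl)Cl | starting material
7 | 2-{[(E)-1,2-dichloroethenyl]oxy}-1,3-dimethoxy-5-(2,4,6-trimethoxyphenoxy)benzene | Cl/C=C(/Cl)Oc1c(OC)cc(Oc2c(OC)cc(OC)cc2OC)cc1OC | intermediate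
8 | 2-[(chloroethynyl)oxy]-1,3-dimethoxy-5-(2,4,6-trimethoxyphenoxy)benzene (not isolated) | ClC#COc1c(OC)cc(Oc2c(OC)cc(OC)cc2OC)cc1OC | intermediate
9 | lithium 2-[2,6-dimethoxy-4-(2,4,6-trimethoxyphenoxy)phenoxy]ethynide (not isolated) | [Li]C#COc1c(OC)cc(Oc2c(OC)cc(OC)cc2OC)cc1OC | intermediate
10 | 2-(ethynyloxy)-1,3-dimethoxy-5-(2,4,6-trimethoxyphenoxy)benzene | C#COc1c(OC)cc(Oc2c(OC)cc(OC)cc2OC)cc1OC | intermediate
11 | bromoacetyl bromide | BrCC(Br)=O | starting material
12 | ethoxyacetylene | CCOC#C | starting material
13 | bromoketene (not isolated) | O=C=CBr | intermediate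
14 | rac-4-bromo-3-ethoxycyclobut-2-en-1-one | CCOC1=CC(=O)C1Br | intermediate
15 | (3Z)-4-bromo-3-ethoxybuta-1,3-dien-1-one (not isolated) | O=C=C/C(OCC)=C/Br | intermediate
16 | rac-4-[(Z)-2-bromo-1-ethoxyethenyl]-3-[2,6-dimethoxy-4-(2,4,6-trimethoxyphenoxy)phenoxy]cyclobut-2-en-1-one (not isolated) | O=C1C=C(Oc2c(OC)cc(Oc3c(OC)cc(OC)cc3OC)cc2OC)C1/C(OCC)=C/Br | intermediate
17 | (3E,5Z)-6-bromo-3-[2,6-dimethoxy-4-(2,4,6-trimethoxyphenoxy)phenoxy]-5-ethoxyhexa-1,3,5-trien-1-one (not isolated) | O=C=C/C(Oc1c(OC)cc(Oc2c(OC)cc(OC)cc2OC)cc1OC)=C\C(OCC)=C\Br | intermediate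
18 | rac-6-bromo-3-[2,6-dimethoxy-4-(2,4,6-trimethoxyphenoxy)phenoxy]-5-ethoxycyclohexa-2,4-dien-1-one (not isolated) | O=C1C=C(Oc2c(OC)cc(Oc3c(OC)cc(OC)cc3OC)cc2OC)C=C(OCC)C1Br | intermediate
19 | 2-bromo-5-[2,6-dimethoxy-4-(2,4,6-trimethoxyphenoxy)phenoxy]-3-ethoxyphenol | CCOc1cc(Oc2c(OC)cc(Oc3c(OC)cc(OC)cc3OC)cc2OC)cc(O)c1Br | intermediate
20 | 2-[4-(4-bromo-3,5-dihydroxyphenoxy)-3,5-dihydroxyphenoxy]benzene-1,3,5-triol | Oc1cc(O)c(Oc2cc(O)c(Oc3cc(O)c(Br)c(O)c3)c(O)c2)c(O)c1 | target

**Count and risks**

Total steps: 8. Longest linear sequence: 7 steps (steps 1, 2, 3, 4, 5, 7, 8); the cyclobutenone branch adds step 6.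

Steps most likely to fail:

1. Step 7. Oligomerization of the terminal aryl ynol ether and self-reaction of the bromovinylketene may outrun the cycloaddition, and excess vinylketene may O-acylate the product phenol. The fallback buys ring C as an arene and attaches it by known chemistry; it sets out from phenol 5 and returns at 20. Iridium-catalysed C–H borylation of commercial 2-bromo-1,3-dimethoxybenzene ([Ir(OMe)(cod)]2, dtbpy, B2pin2, THF, 80 °C) is sterically directed to the only C–H not next to a substituent and would give 2-(4-bromo-3,5-dimethoxyphenyl)-4,4,5,5-tetramethyl-1,3,2-dioxaborolane F1. NaIO4 and NH4OAc in aqueous acetone would free (4-bromo-3,5-dimethoxyphenyl)boronic acid F2. Chan–Lam coupling of F2 with 5 (Cu(OAc)2, pyridine, 4 Å sieves, CH2Cl2, air) would give 2-bromo-5-[2,6-dimethoxy-4-(2,4,6-trimethoxyphenoxy)phenoxy]-1,3-dimethoxybenzene F3. BBr3 as in step 8 would cleave its seven methyl ethers to 20.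

2. Step 6. Bromoketene may polymerize, or the amine may be N-alkylated by the bromoacetyl unit, faster than the cycloaddition, and the vinylogous ester may hydrolyse on purification. The fallback introduces bromine by radical substitution on a preformed ring; it sets out from 12 and returns at 14. Acetyl chloride and Et3N would generate ketene F4 in the presence of 12 (Et2O, 0 °C), the known (2+2) cycloaddition giving 3-ethoxycyclobut-2-en-1-one F5. Wohl–Ziegler bromination (NBS, AIBN or light, PhCF3) would abstract a C4 hydrogen; the resulting delocalized radical is symmetric about the carbonyl, so bromine capture at either end gives 14.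

3. Step 2. C–O bond formation with the di-ortho-methoxy phenoxide may be slow, and the electron-rich phenol may degrade oxidatively under copper. The fallback forms the A–B ether by nucleophilic aromatic substitution and makes steps 1–3 unnecessary; it sets out from 3 and returns at 5. Phenol 3 and commercial 4-fluoro-2,6-dimethoxybenzaldehyde (K2CO3, DMF, 120 °C) would give 2,6-dimethoxy-4-(2,4,6-trimethoxyphenoxy)benzaldehyde F6, the para-formyl group activating the fluoride. Baeyer–Villiger oxidation (mCPBA, CH2Cl2) would give 2,6-dimethoxy-4-(2,4,6-trimethoxyphenoxy)phenyl formate F7, and K2CO3 in MeOH would release 5.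

**Further compounds**

F1 | step 7 | 2-(4-bromo-3,5-dimethoxyphenyl)-4,4,5,5-tetramethyl-1,3,2-dioxaborolane | COc1cc(cc(OC)c1Br)B1OC(C)(C)C(C)(C)O1
F2 | step 7 | (4-bromo-3,5-dimethoxyphenyl)boronic acid | COc1cc(B(O)O)cc(OC)c1Br
F3 | step 7 | 2-bromo-5-[2,6-dimethoxy-4-(2,4,6-trimethoxyphenoxy)phenoxy]-1,3-dimethoxybenzene | COc1cc(Oc2c(OC)cc(Oc3c(OC)cc(OC)cc3OC)cc2OC)cc(OC)c1Br
F4 | step 6 | ketene (not isolated) | C=C=O
F5 | step 6 | 3-ethoxycyclobut-2-en-1-one | CCOC1=CC(=O)C1
F6 | step 2 | 2,6-dimethoxy-4-(2,4,6-trimethoxyphenoxy)benzaldehyde | COc1cc(Oc2c(OC)cc(OC)cc2OC)cc(OC)c1C=O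
F7 | step 2 | 2,6-dimethoxy-4-(2,4,6-trimethoxyphenoxy)phenyl formate | COc1cc(Oc2c(OC)cc(OC)cc2OC)cc(OC)c1OC=O
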